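**Plan**

- Retrosynthesis: remove the acetate; cut the carbinol–C(=CH2) bond (alkenyl iodide 22 + aldehyde 32); in the cyclohexenone (C1 carbonyl, C2 vinylic CH, C3, C4 quaternary, C5 CHMe, C6 CH2) cut C1–C2 and C5–C6 in one event; then cut C4–C5 by a Claisen transform.
- Enabling feature: C1(=O)–C6H2 is a ketene unit lodged between the stereogenic C5 and the vinylic C2. A diazomethyl ketone on C5 releases it by Wolff shift (C5–C6), and an (E)-vinylsilane at C2 captures it (C1–C2), closing the six-membered ring.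
- Helper: one SiMe3 group carries the stereocentre of a silyl carbinol, relays it through a chair Ireland–Claisen rearrangement to C4/C5, steers the acylation to C2 and leaves as Me3SiCl in the key step.
- Forward order: Z-tetrasubstituted allylic alcohol → (S)-silyl carbinol → propionate → Claisen acid → diazoketone → ring → alkenyl iodide; side chain from a pentynyl ether and 4-bromofuranone; union by Nozaki–Hiyama–Kishi coupling; acetylation.
- Stereochemistry: C4 and C5 come from the (S)-silyl carbinol (Ipc2BCl reduction) by Claisen chirality transfer and retention in the Wolff shift; the E-alkene from syn-carboalumination; the (R)-carbinol from ligand-controlled alkenylchromium addition.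

Key step: step 9

Assumption: compounds 4, 23 and 28 are taken as purchasable, and the antipode of the oxazoline–sulfonamide ligand used in step 17 is the one that directs the alkenylchromium to the Si face of aldehyde 32.

**Route**

Step 1
Reactants: 1 but-2-yn-1-ol
Product: 3 (Z)-3-iodo-2-methylbut-2-en-1-ol, via cyclic alkenylmagnesium alkoxide 2 (not isolated)
Conditions: MeMgBr (3 equiv), CuI (10 mol %), Et2O, 0 °C → rt; then N-iodosuccinimide, THF, −40 → 0 °C; aq. NH4Cl
Reagents that add atoms: methylmagnesium bromide C[Mg]Br; N-iodosuccinimide O=C1CCC(=O)N1I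
Why: Copper-catalysed anti-carbomagnesiation of the propargylic alkoxide delivers methyl to the carbon next to CH2O and holds magnesium on the distal carbon in a five-membered chelate, so iodination with retention should give the tetrasubstituted alkene with CH2OH and iodine cis.

Step 2
Reactants: 3 (Z)-3-iodo-2-methylbut-2-en-1-ol; 4 (4-bromobut-1-yn-1-yl)trimethylsilane
Product: 6 (Z)-2,3-dimethyl-7-(trimethylsilyl)hept-2-en-6-yn-1-ol, via butynylzinc bromide 5 (not isolated)
Conditions: 4, Zn dust, LiCl, THF, 40 °C; then 3, Pd(OAc)2 (2 mol %), SPhos (4 mol %), THF, rt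
Reagents that add atoms: none
Why: Negishi sp2–sp3 coupling proceeds with retention at the alkenyl iodide and the biarylphosphine catalyst tolerates the free hydroxyl, so the new chain should end cis to CH2OH.

Step 3
Reactants: 6 (Z)-2,3-dimethyl-7-(trimethylsilyl)hept-2-en-6-yn-1-ol
Product: 8 rac-(Z)-2,3-dimethyl-1,7-bis(trimethylsilyl)hept-2-en-6-yn-1-ol, via allyl trimethylsilyl ether 7 (not isolated)
Conditions: n-BuLi, THF, −78 °C; TMSCl, → 0 °C; s-BuLi, −78 → −40 °C; AcOH, −78 °C
Reagents that add atoms: chlorotrimethylsilane C[Si](C)(C)Cl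
Why: Deprotonation of the allyl silyl ether next to oxygen is followed by 1,2-migration of silicon from O to C (retro-Brook rearrangement), the fully substituted γ-carbon disfavouring the 1,4-shift; the new carbinol centre is racemic at this stage.

Step 4
Reactants: 8 rac-(Z)-2,3-dimethyl-1,7-bis(trimethylsilyl)hept-2-en-6-yn-1-ol
Product: 9 (Z)-2,3-dimethyl-1,7-bis(trimethylsilyl)hept-2-en-6-yn-1-one
Conditions: DMP, CH2Cl2, 0 °C → rt, in the dark
Reagents that add atoms: none
Why: Dess–Martin oxidation of the α-silyl carbinol to the alkenyl acylsilane erases the racemic centre under neutral conditions that should leave the Z-alkene and both C–Si bonds intact.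

Step 5
Reactants: 9 (Z)-2,3-dimethyl-1,7-bis(trimethylsilyl)hept-2-en-6-yn-1-one
Product: 11 (1S,2Z)-2,3-dimethyl-1,7-bis(trimethylsilyl)hept-2-en-6-yn-1-ol, via isopinocampheylchloroborinate 10 (not isolated)
Conditions: (+)-Ipc2BCl, THF, −25 °C → rt; then HN(CH2CH2OH)2, Et2O
Reagents that add atoms: none
Why: Asymmetric reduction of an acylsilane with chlorodiisopinocampheylborane delivers hydride through a cyclic boat transition state with SiMe3 in the place of the large substituent, which for the reagent made from (−)-α-pinene should set the (S)-carbinol.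

Step 6
Reactants: 11 (1S,2Z)-2,3-dimethyl-1,7-bis(trimethylsilyl)hept-2-en-6-yn-1-ol
Product: 12 (1S,2Z)-2,3-dimethyl-1,7-bis(trimethylsilyl)hept-2-en-6-yn-1-yl propanoate
Conditions: (EtCO)2O, Et3N, DMAP (cat.), CH2Cl2, 0 °C → rt
Reagents that add atoms: propanoic anhydride CCC(=O)OC(=O)CC
Why: DMAP-catalysed esterification of the hindered carbinol without a metal alkoxide avoids Brook rearrangement and leaves the stereocentre untouched.

Step 7
Reactants: 12 (1S,2Z)-2,3-dimethyl-1,7-bis(trimethylsilyl)hept-2-en-6-yn-1-yl propanoate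
Product: 15 (2S,3R,4E)-2,3,4-trimethyl-5-(trimethylsilyl)-3-[4-(trimethylsilyl)but-3-yn-1-yl]pent-4-enoic acid, via (Z)-silyl ketene acetal 13 (not isolated), via trimethylsilyl ester 14 (not isolated)
Conditions: LDA, THF/DMPU (4:1), −78 °C; TMSCl, Et3N; −78 °C → rt, then 50 °C; 1 M HCl
Reagents that add atoms: none
Why: Ireland–Claisen rearrangement through a chair transition state, in which the (Z)-ketene acetal formed in the polar medium puts the C5 methyl equatorial and the carbinol SiMe3 sits equatorial to avoid the axial chain on C4, should transfer the (S)-carbinol chirality to C4 (quaternary) and C5 together and give the (E)-vinylsilane.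

Step 8
Reactants: 15 (2S,3R,4E)-2,3,4-trimethyl-5-(trimethylsilyl)-3-[4-(trimethylsilyl)but-3-yn-1-yl]pent-4-enoic acid
Product: 17 (3S,4R,5E)-1-diazo-3,4,5-trimethyl-6-(trimethylsilyl)-4-[4-(trimethylsilyl)but-3-yn-1-yl]hex-5-en-2-one, via acid chloride 16 (not isolated)
Conditions: 1-chloro-N,N,2-trimethylprop-1-en-1-amine, CH2Cl2, 0 °C → rt; then CH2N2 (excess), Et2O, 0 °C
Reagents that add atoms: diazomethane C=[N+]=[N-]
Why: Neutral formation of the acid chloride (no HCl, so the vinylsilane survives, and no amine base, so C5 is not epimerised) followed by acylation of diazomethane is the first half of an Arndt–Eistert homologation.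

Step 9
Reactants: 17 (3S,4R,5E)-1-diazo-3,4,5-trimethyl-6-(trimethylsilyl)-4-[4-(trimethylsilyl)but-3-yn-1-yl]hex-5-en-2-one
Product: 20 (4R,5R)-3,4,5-trimethyl-4-[4-(trimethylsilyl)but-3-yn-1-yl]cyclohex-2-en-1-one, via ketene 18 (not isolated), via chloro(ethyl)aluminium dienolate 19 (not isolated)
Conditions: hν (365 nm), CH2Cl2, −78 °C; then EtAlCl2 (2.5 equiv), −78 → −20 °C; aq. Rochelle salt
Reagents that add atoms: none
Why: Proposed new method: photolysis triggers the Wolff 1,2-shift in which C5 migrates with retention from the acyl carbon to the diazo carbon (new C5–C6 bond) and leaves ketene 18; EtAlCl2 then binds the ketene oxygen, the acylium-like C1 is attacked by the ipso carbon C2 of the (E)-vinylsilane (new C1–C2 bond), and the β-silyl tertiary cation at C3 loses Me3SiCl to give dienolate 19, which is protonated at C6 on work-up. The closest known reaction types are the Arndt–Eistert homologation, the Lewis acid-promoted ketene–alkene cycloaddition and the vinylsilane-terminated acylium cyclisation; a ketene has not been shown as the acyl donor toward a vinylsilane. The six-membered ring closes in the 6-endo mode with respect to the C2=C3 bond, the only mode that places the cation β to silicon and on a tertiary carbon. No new stereocentre arises: C5 keeps its configuration through the suprafacial shift and the quaternary C4 is a spectator. The step needs chemoselectivity for Wolff rearrangement over carbene cyclopropanation of the γ,δ-alkene, secured by direct irradiation at low temperature without a metal, and regioselectivity for C2, secured by the silyl group and by the strain of the alternative bicyclo[2.2.0]hexanone and eight-membered closures. Loss of silicon fixes the double bond at C2=C3 and forestalls a Wagner–Meerwein shift from C4.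

Step 10
Reactants: 20 (4R,5R)-3,4,5-trimethyl-4-[4-(trimethylsilyl)but-3-yn-1-yl]cyclohex-2-en-1-one
Product: 21 (4R,5R)-4-(but-3-yn-1-yl)-3,4,5-trimethylcyclohex-2-en-1-one
Conditions: K2CO3 (cat.), MeOH, rt
Reagents that add atoms: none
Why: Base-catalysed methanolysis cleaves the alkynyl C–Si bond (protodesilylation of an alkynylsilane), and C5, being β to the ketone, cannot epimerise.

Step 11
Reactants: 21 (4R,5R)-4-(but-3-yn-1-yl)-3,4,5-trimethylcyclohex-2-en-1-one
Product: 22 (4R,5R)-4-(3-iodobut-3-en-1-yl)-3,4,5-trimethylcyclohex-2-en-1-one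
Conditions: TMSCl, NaI, H2O (0.5 equiv), MeCN, 0 °C → rt
Reagents that add atoms: sodium iodide [Na+].[I-]
Why: Hydrogen iodide generated in situ adds to the terminal alkyne in the Markovnikov sense (hydroiodination) to give the 2-iodo-1-alkene, while conjugate addition to the β,β-disubstituted enone is reversible and unproductive.

Step 12
Reactants: 23 tert-butyldimethyl(pent-4-yn-1-yloxy)silane
Product: 26 (E)-7-(tert-butyldimethylsilyloxy)-4-methylhept-3-en-1-ol, via alkenyldimethylalane 24 (not isolated), via lithium alkenylalanate 25 (not isolated)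
Conditions: Me3Al (2 equiv), Cp2ZrCl2 (0.25 equiv), CH2Cl2, 0 °C → rt; then n-BuLi, hexane/THF, −30 °C; ethylene oxide, −30 → 0 °C; aq. Rochelle salt
Reagents that add atoms: trimethylaluminium C[Al](C)C; ethylene oxide C1CO1
Why: Zirconium-catalysed syn-carboalumination of the terminal alkyne places methyl on the internal carbon and fixes the E-trisubstituted alkene, and the derived alanate opens ethylene oxide with retention of alkene geometry.

Step 13
Reactants: 26 (E)-7-(tert-butyldimethylsilyloxy)-4-methylhept-3-en-1-ol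
Product: 27 (E)-tert-butyl[(7-iodo-4-methylhept-4-en-1-yl)oxy]dimethylsilane
Conditions: PPh3, N-iodosuccinimide, CH2Cl2, 0 °C → rt
Reagents that add atoms: N-iodosuccinimide O=C1CCC(=O)N1I
Why: Appel-type iodination of the primary alcohol through the alkoxyphosphonium salt should leave the silyl ether and the alkene untouched.

Step 14
Reactants: 27 (E)-tert-butyl[(7-iodo-4-methylhept-4-en-1-yl)oxy]dimethylsilane; 28 4-bromofuran-2(5H)-one
Product: 30 4-[(E)-7-(tert-butyldimethylsilyloxy)-4-methylhept-3-en-1-yl]furan-2(5H)-one, via alkylzinc iodide 29 (not isolated)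
Conditions: 27, Zn dust (TMSCl-activated), THF, 40 °C; then 28, PdCl2(dppf) (3 mol %), THF, rt
Reagents that add atoms: none
Why: Zinc insertion into the primary iodide and Negishi coupling with the vinylogous acyl bromide, whose C–Br bond adds readily to zerovalent palladium, should install the β-alkyl butenolide without touching the E-alkene.

Step 15
Reactants: 30 4-[(E)-7-(tert-butyldimethylsilyloxy)-4-methylhept-3-en-1-yl]furan-2(5H)-one
Product: 31 4-[(E)-7-hydroxy-4-methylhept-3-en-1-yl]furan-2(5H)-one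
Conditions: HF·pyridine, THF/pyridine, 0 °C → rt
Reagents that add atoms: none
Why: Fluoride-mediated cleavage of the silyl ether under buffered acidic conditions should not isomerise the butenolide.

Step 16
Reactants: 31 4-[(E)-7-hydroxy-4-methylhept-3-en-1-yl]furan-2(5H)-one
Product: 32 (E)-4-methyl-7-(5-oxo-2,5-dihydrofuran-3-yl)hept-4-enal
Conditions: DMP, NaHCO3, CH2Cl2, 0 °C → rt
Reagents that add atoms: none
Why: Dess–Martin oxidation of the primary alcohol gives the aldehyde under buffered conditions without migration of the trisubstituted alkene.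

Step 17
Reactants: 22 (4R,5R)-4-(3-iodobut-3-en-1-yl)-3,4,5-trimethylcyclohex-2-en-1-one; 32 (E)-4-methyl-7-(5-oxo-2,5-dihydrofuran-3-yl)hept-4-enal
Product: 34 4-[(3E,7R)-7-hydroxy-4-methyl-8-methylidene-10-[(1R,6R)-1,2,6-trimethyl-4-oxocyclohex-2-en-1-yl]dec-3-en-1-yl]furan-2(5H)-one, via alkenylchromium dichloride 33 (not isolated)
Conditions: CrCl2 (3 equiv), NiCl2 (1 mol %), 4-isopropyl-2-(2-methanesulfonamidophenyl)-2-oxazoline ligand (3.3 equiv, antipode for Si-face attack), Et3N, THF, rt
Reagents that add atoms: none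
Why: Nozaki–Hiyama–Kishi coupling, in which the alkenylchromium reagent formed by nickel-catalysed activation of the C–I bond adds to the aldehyde in preference to the enone and the lactone, should give the (R)-carbinol because the chromium-bound chiral sulfonamide ligand selects the Si face.

Step 18
Reactants: 34 4-[(3E,7R)-7-hydroxy-4-methyl-8-methylidene-10-[(1R,6R)-1,2,6-trimethyl-4-oxocyclohex-2-en-1-yl]dec-3-en-1-yl]furan-2(5H)-one
Product: 35 4-[(3E,7R)-7-acetoxy-4-methyl-8-methylidene-10-[(1R,6R)-1,2,6-trimethyl-4-oxocyclohex-2-en-1-yl]dec-3-en-1-yl]furan-2(5H)-one (target)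
Conditions: Ac2O, pyridine, DMAP (cat.), CH2Cl2, 0 °C → rt
Reagents that add atoms: acetic anhydride CC(=O)OC(C)=O
Why: DMAP-catalysed acetylation of the secondary allylic alcohol occurs at oxygen with retention of configuration.

**Compound list**

1 | but-2-yn-1-ol | CC#CCO | starting material
2 | 3,4-dimethyl-2,5-dihydro-1,2-oxamagnesole (cyclic alkenylmagnesium alkoxide) | CC1=C(C)[Mg]OC1 | intermediate
3 | (Z)-3-iodo-2-methylbut-2-en-1-ol | OC/C(C)=C(C)\I | intermediate
4 | (4-bromobut-1-yn-1-yl)trimethylsilane | C[Si](C)(C)C#CCCBr | starting material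
5 | [4-(trimethylsilyl)but-3-yn-1-yl]zinc bromide | C[Si](C)(C)C#CCC[Zn]Br | intermediate
6 | (Z)-2,3-dimethyl-7-(trimethylsilyl)hept-2-en-6-yn-1-ol | OC/C(C)=C(C)\CCC#C[Si](C)(C)C | intermediate
7 | (Z)-[2,3-dimethyl-7-(trimethylsilyl)hept-2-en-6-yn-1-yl]oxytrimethylsilane | C[Si](C)(C)OC/C(C)=C(C)\CCC#C[Si](C)(C)C | intermediate
8 | rac-(Z)-2,3-dimethyl-1,7-bis(trimethylsilyl)hept-2-en-6-yn-1-ol | OC([Si](C)(C)C)/C(C)=C(C)\CCC#C[Si](C)(C)C | intermediate
9 | (Z)-2,3-dimethyl-1,7-bis(trimethylsilyl)hept-2-en-6-yn-1-one | O=C([Si](C)(C)C)/C(C)=C(C)\CCC#C[Si](C)(C)C | intermediate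
10 | chloro(isopinocampheyl)borinic ester of 11 | ClB(O[C@@H]([Si](C)(C)C)/C(C)=C(C)\CCC#C[Si](C)(C)C)[C@H]1C[C@H]2C[C@@H]([C@@H]1C)C2(C)C | intermediate
11 | (1S,2Z)-2,3-dimethyl-1,7-bis(trimethylsilyl)hept-2-en-6-yn-1-ol | O[C@@H]([Si](C)(C)C)/C(C)=C(C)\CCC#C[Si](C)(C)C | intermediate
12 | (1S,2Z)-2,3-dimethyl-1,7-bis(trimethylsilyl)hept-2-en-6-yn-1-yl propanoate | CCC(=O)O[C@@H]([Si](C)(C)C)/C(C)=C(C)\CCC#C[Si](C)(C)C | intermediate
13 | (Z)-O-trimethylsilyl ketene acetal of 12 | C/C=C(\O[Si](C)(C)C)O[C@@H]([Si](C)(C)C)/C(C)=C(C)\CCC#C[Si](C)(C)C | intermediate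
14 | trimethylsilyl ester of 15 | C[C@H](C(=O)O[Si](C)(C)C)[C@@](C)(CCC#C[Si](C)(C)C)/C(C)=C/[Si](C)(C)C | intermediate
15 | (2S,3R,4E)-2,3,4-trimethyl-5-(trimethylsilyl)-3-[4-(trimethylsilyl)but-3-yn-1-yl]pent-4-enoic acid | C[C@H](C(=O)O)[C@@](C)(CCC#C[Si](C)(C)C)/C(C)=C/[Si](C)(C)C | intermediate
16 | acid chloride of 15 | C[C@H](C(Cl)=O)[C@@](C)(CCC#C[Si](C)(C)C)/C(C)=C/[Si](C)(C)C | intermediate
17 | (3S,4R,5E)-1-diazo-3,4,5-trimethyl-6-(trimethylsilyl)-4-[4-(trimethylsilyl)but-3-yn-1-yl]hex-5-en-2-one | C[C@H](C(=O)C=[N+]=[N-])[C@@](C)(CCC#C[Si](C)(C)C)/C(C)=C/[Si](C)(C)C | intermediate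
18 | (3R,4R,5E)-3,4,5-trimethyl-6-(trimethylsilyl)-4-[4-(trimethylsilyl)but-3-yn-1-yl]hexa-1,5-dien-1-one (ketene) | O=C=C[C@@H](C)[C@@](C)(CCC#C[Si](C)(C)C)/C(C)=C/[Si](C)(C)C | intermediate
19 | chloro(ethyl)aluminium (3R,4R)-3,4,5-trimethyl-4-[4-(trimethylsilyl)but-3-yn-1-yl]cyclohexa-1,5-dien-1-olate | CC[Al](Cl)OC1=C[C@@H](C)[C@@](C)(CCC#C[Si](C)(C)C)C(C)=C1 | intermediate
20 | (4R,5R)-3,4,5-trimethyl-4-[4-(trimethylsilyl)but-3-yn-1-yl]cyclohex-2-en-1-one | C[Si](C)(C)C#CCC[C@@]1(C)C(C)=CC(=O)C[C@H]1C | intermediate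
21 | (4R,5R)-4-(but-3-yn-1-yl)-3,4,5-trimethylcyclohex-2-en-1-one | C#CCC[C@@]1(C)C(C)=CC(=O)C[C@H]1C | intermediate
22 | (4R,5R)-4-(3-iodobut-3-en-1-yl)-3,4,5-trimethylcyclohex-2-en-1-one | C=C(I)CC[C@@]1(C)C(C)=CC(=O)C[C@H]1C | intermediate
23 | tert-butyldimethyl(pent-4-yn-1-yloxy)silane | C#CCCCO[Si](C)(C)C(C)(C)C | starting material
24 | [(E)-5-(tert-butyldimethylsilyloxy)-2-methylpent-1-en-1-yl]dimethylalane | C[Al](C)/C=C(\C)CCCO[Si](C)(C)C(C)(C)C | intermediate
25 | lithium butyl[(E)-5-(tert-butyldimethylsilyloxy)-2-methylpent-1-en-1-yl]dimethylaluminate | [Li+].CCCC[Al-](C)(C)/C=C(\C)CCCO[Si](C)(C)C(C)(C)C | intermediate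
26 | (E)-7-(tert-butyldimethylsilyloxy)-4-methylhept-3-en-1-ol | OCC/C=C(\C)CCCO[Si](C)(C)C(C)(C)C | intermediate
27 | (E)-tert-butyl[(7-iodo-4-methylhept-4-en-1-yl)oxy]dimethylsilane | ICC/C=C(\C)CCCO[Si](C)(C)C(C)(C)C | intermediate
28 | 4-bromofuran-2(5H)-one | O=C1C=C(Br)CO1 | starting material
29 | [(E)-7-(tert-butyldimethylsilyloxy)-4-methylhept-3-en-1-yl]zinc iodide | I[Zn]CC/C=C(\C)CCCO[Si](C)(C)C(C)(C)C | intermediate
30 | 4-[(E)-7-(tert-butyldimethylsilyloxy)-4-methylhept-3-en-1-yl]furan-2(5H)-one | O=C1OCC(CC/C=C(\C)CCCO[Si](C)(C)C(C)(C)C)=C1 | intermediate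
31 | 4-[(E)-7-hydroxy-4-methylhept-3-en-1-yl]furan-2(5H)-one | OCCC/C(C)=C/CCC1=CC(=O)OC1 | intermediate
32 | (E)-4-methyl-7-(5-oxo-2,5-dihydrofuran-3-yl)hept-4-enal | O=CCC/C(C)=C/CCC1=CC(=O)OC1 | intermediate
33 | dichloro{4-[(1R,6R)-1,2,6-trimethyl-4-oxocyclohex-2-en-1-yl]but-1-en-2-yl}chromium | C=C([Cr](Cl)Cl)CC[C@@]1(C)C(C)=CC(=O)C[C@H]1C | intermediate
34 | 4-[(3E,7R)-7-hydroxy-4-methyl-8-methylidene-10-[(1R,6R)-1,2,6-trimethyl-4-oxocyclohex-2-en-1-yl]dec-3-en-1-yl]furan-2(5H)-one | C=C(CC[C@@]1(C)C(C)=CC(=O)C[C@H]1C)[C@@H](CC/C(C)=C/CCC1=CC(=O)OC1)O | intermediate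
35 | 4-[(3E,7R)-7-acetoxy-4-methyl-8-methylidene-10-[(1R,6R)-1,2,6-trimethyl-4-oxocyclohex-2-en-1-yl]dec-3-en-1-yl]furan-2(5H)-one (CNP0204194.1) | C=C(CC[C@@]1(C)C(C)=CC(=O)C[C@H]1C)[C@@H](CC/C(C)=C/CCC1=CC(=O)OC1)OC(C)=O | target

**Step count**

Total: 18 steps. Longest linear sequence: 13 steps (steps 1–11, 17, 18, from but-2-yn-1-ol).

**Steps most likely to fail**

1. Step 9 (proposed method). What may go wrong: the ketene may dimerise or be intercepted by adventitious water before the Lewis acid-activated ipso-acylation, or the carbene may leak into cyclopropanation of the vinylsilane. Fallback, from 17 back to 20: the Wolff rearrangement is run with PhCO2Ag and Et3N in aqueous dioxane, so that water traps ketene 18 as the homologated acid F1 (Arndt–Eistert homologation). 1-Chloro-N,N,2-trimethylprop-1-en-1-amine converts it into the acid chloride F2, and AlCl3 in CH2Cl2 (−78 → 0 °C) effects the known vinylsilane-terminated intramolecular acylation to 20. The two bonds are then made in separate operations.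

2. Step 7. What may go wrong: incomplete control of the ketene acetal geometry, which erodes the configuration at C5, or slow rearrangement at the tetrasubstituted alkene with competing C-silylation. Fallback, from 11 back to 15: the C5 methyl is taken out of the rearrangement and introduced under auxiliary control. Alcohol 11 is acetylated (Ac2O, DMAP) to the acetate F3; LDA and TMSCl give the silyl ketene acetal F4, which rearranges through the same chair to the silyl ester F5 and, on work-up, the acid F6, in which only C4 is set. DCC/DMAP coupling with (S)-4-benzyloxazolidin-2-one gives the imide F7; NaHMDS then MeI methylates the Z-enolate on the face away from the benzyl group to give the methylated imide F8; LiOH/H2O2 removes the auxiliary and returns 15.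

3. Step 17. What may go wrong: insufficient facial selectivity in the addition to an unbranched aldehyde, leaving epimers that differ only at a centre remote from the ring.

Further compounds
F1 | step 9 | (3R,4R,5E)-3,4,5-trimethyl-6-(trimethylsilyl)-4-[4-(trimethylsilyl)but-3-yn-1-yl]hex-5-enoic acid | C[C@H](CC(=O)O)[C@@](C)(CCC#C[Si](C)(C)C)/C(C)=C/[Si](C)(C)C
F2 | step 9 | (3R,4R,5E)-3,4,5-trimethyl-6-(trimethylsilyl)-4-[4-(trimethylsilyl)but-3-yn-1-yl]hex-5-enoyl chloride | C[C@H](CC(Cl)=O)[C@@](C)(CCC#C[Si](C)(C)C)/C(C)=C/[Si](C)(C)C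
F3 | step 7 | (1S,2Z)-2,3-dimethyl-1,7-bis(trimethylsilyl)hept-2-en-6-yn-1-yl acetate | CC(=O)O[C@@H]([Si](C)(C)C)/C(C)=C(C)\CCC#C[Si](C)(C)C
F4 | step 7 | O-trimethylsilyl ketene acetal of F3 | C=C(O[Si](C)(C)C)O[C@@H]([Si](C)(C)C)/C(C)=C(C)\CCC#C[Si](C)(C)C
F5 | step 7 | trimethylsilyl ester of F6 | C[Si](C)(C)OC(=O)C[C@@](C)(CCC#C[Si](C)(C)C)/C(C)=C/[Si](C)(C)C
F6 | step 7 | (3R,4E)-3,4-dimethyl-5-(trimethylsilyl)-3-[4-(trimethylsilyl)but-3-yn-1-yl]pent-4-enoic acid | OC(=O)C[C@@](C)(CCC#C[Si](C)(C)C)/C(C)=C/[Si](C)(C)C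
F7 | step 7 | (S)-4-benzyl-3-[(3R,4E)-3,4-dimethyl-5-(trimethylsilyl)-3-[4-(trimethylsilyl)but-3-yn-1-yl]pent-4-enoyl]oxazolidin-2-one | O=C1OC[C@H](Cc2ccccc2)N1C(=O)C[C@@](C)(CCC#C[Si](C)(C)C)/C(C)=C/[Si](C)(C)C
F8 | step 7 | (S)-4-benzyl-3-[(2S,3R,4E)-2,3,4-trimethyl-5-(trimethylsilyl)-3-[4-(trimethylsilyl)but-3-yn-1-yl]pent-4-enoyl]oxazolidin-2-one | O=C1OC[C@H](Cc2ccccc2)N1C(=O)[C@@H](C)[C@@](C)(CCC#C[Si](C)(C)C)/C(C)=C/[Si](C)(C)C
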